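**Strategy.** The cyclohexene (C1–C6) is not made directly: it is traced back across its C1–C2 bond to a four-membered ring C1–C6–C5–C4 that carries the future C3(Me)=C2 unit as an (E)-alkenyl group on C4. The key step is an ionic vinylcyclobutane–cyclohexene rearrangement: Lewis-acid chelation of the o-hydroxyaryl ketone on C1 ionises the strained C1–C4 bond, and the enolate recaptures the allyl cation at C2, so that the ring grows by two atoms, C1 and C2 are set and the C6 stereocentre is carried through. The cyclobutane comes from an enantioselective radical-anion [2+2] cycloaddition of silylated cardamonin with a vinyl ketone, followed by enol triflate methylation.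

Key step: step 7

Numbering used for the target ring: C1 (aroyl-bearing CH), C2 (prenyl-bearing CH), C3 (C–CH3, sp2), C4 (=CH), C5 (CH2), C6 (phenyl-bearing CH). The same atom labels are kept for the cyclobutane precursors.

Assumption 1: cardamonin, 5-bromo-2-methylpent-2-ene and N-methoxy-N-methylacrylamide are taken as commercial.
Assumption 2: the sense of induction of the chiral europium Lewis acid for a 2',6'-dioxygenated chalcone is assigned by analogy; the ligand antipode is chosen so that the phenyl-bearing carbon is formed with the (R) configuration.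

Step 1
Reactants: 1 cardamonin [(E)-1-(2,4-dihydroxy-6-methoxyphenyl)-3-phenylprop-2-en-1-one]
Product: 2 (E)-1-[2,4-bis(tert-butyldimethylsilyloxy)-6-methoxyphenyl]-3-phenylprop-2-en-1-one
Conditions: TBSOTf (2.5 equiv), 2,6-lutidine, CH2Cl2, 0 °C → rt
Reagents that add atoms: tert-butyldimethylsilyl trifluoromethanesulfonate, CC(C)(C)[Si](C)(C)OS(=O)(=O)C(F)(F)F
Why: O-silylation with the silyl triflate converts both phenols, including the hydrogen-bonded 2'-OH, into TBS ethers so that no acidic OH interferes with the later enolate and cuprate steps; no stereocentre is formed.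

Step 2
Reactants: 3 5-bromo-2-methylpent-2-ene; 4 N-methoxy-N-methylprop-2-enamide
Product: 6 7-methylocta-1,6-dien-3-one, via (4-methylpent-3-en-1-yl)magnesium bromide 5 (not isolated)
Conditions: Mg, THF, rt; then 4, −78 → 0 °C; cold 1 M HCl
Reagents that add atoms: none
Why: Weinreb ketone synthesis, in which the Grignard reagent adds once to the amide through a stable magnesium chelate and the cold acidic quench releases the vinyl ketone while protonating the liberated amine so that it cannot add in aza-Michael fashion.

Step 3
Reactants: 2 (E)-1-[2,4-bis(tert-butyldimethylsilyloxy)-6-methoxyphenyl]-3-phenylprop-2-en-1-one; 6 7-methylocta-1,6-dien-3-one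
Product: 7 [2,4-bis(tert-butyldimethylsilyloxy)-6-methoxyphenyl][(1S,2S,4R)-2-(5-methylhex-4-enoyl)-4-phenylcyclobutyl]methanone (all-trans)
Conditions: 6 (5 equiv), Ru(bpy)3Cl2 (5 mol %), Eu(OTf)3 (10 mol %), chiral Schiff-base amino amide ligand (20 mol %), i-Pr2NEt, MeCN, visible light, −20 °C
Reagents that add atoms: none
Why: Crossed radical-anion [2+2] photocycloaddition under photoredox/chiral Lewis acid dual catalysis, in which the Eu-bound chalcone is reduced, its β-carbon adds to the CH2 terminus of the vinyl ketone and the α-acyl radical closes on the enolate carbon (head-to-head), so that the phenyl-bearing stereocentre is set by the chiral Lewis acid in the first C–C bond formation, the two enolisable acyl-bearing centres settle trans, and the configuration at the 5-methylhexenoyl-bearing carbon is of no consequence because that carbon becomes sp2 in step 7.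

Step 4
Reactants: 7 [2,4-bis(tert-butyldimethylsilyloxy)-6-methoxyphenyl][(1S,2S,4R)-2-(5-methylhex-4-enoyl)-4-phenylcyclobutyl]methanone
Product: 9 (1Z)-1-{(1S,2S,3R)-2-[2,4-bis(tert-butyldimethylsilyloxy)-6-methoxybenzoyl]-3-phenylcyclobutyl}-5-methylhexa-1,4-dien-1-yl trifluoromethanesulfonate, via potassium (Z)-enolate 8 (not isolated)
Conditions: KHMDS (1.05 equiv), THF, −78 °C; then PhNTf2, −78 → −20 °C
Reagents that add atoms: N-phenylbis(trifluoromethanesulfonimide), O=S(=O)(N(c1ccccc1)S(=O)(=O)C(F)(F)F)C(F)(F)F
Why: Enol triflate formation, in which kinetic deprotonation by the hindered amide should occur at the unhindered chain α-CH2 and not at either cyclobutyl methine, the bulky cyclobutyl residue should enforce the (Z)-enolate through allylic strain, and O-triflation fixes that geometry.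

Step 5
Reactants: 9 (1Z)-1-{(1S,2S,3R)-2-[2,4-bis(tert-butyldimethylsilyloxy)-6-methoxybenzoyl]-3-phenylcyclobutyl}-5-methylhexa-1,4-dien-1-yl trifluoromethanesulfonate
Product: 10 [2,4-bis(tert-butyldimethylsilyloxy)-6-methoxyphenyl]{(1R,2S,4R)-2-[(2E)-6-methylhepta-2,5-dien-2-yl]-4-phenylcyclobutyl}methanone
Conditions: Me2CuLi (from MeLi and CuI), THF, −20 °C
Reagents that add atoms: lithium dimethylcuprate, [Li+].C[Cu-]C
Why: Cuprate cross-coupling of an alkenyl triflate replaces OTf by methyl with retention of the alkene geometry and so gives the (E)-trisubstituted alkenyl group, while the hindered di-ortho-substituted aryl ketone and the aryl silyl ethers should not react with the dialkylcuprate at low temperature.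

Step 6
Reactants: 10 [2,4-bis(tert-butyldimethylsilyloxy)-6-methoxyphenyl]{(1R,2S,4R)-2-[(2E)-6-methylhepta-2,5-dien-2-yl]-4-phenylcyclobutyl}methanone
Product: 11 (2,4-dihydroxy-6-methoxyphenyl){(1R,2S,4R)-2-[(2E)-6-methylhepta-2,5-dien-2-yl]-4-phenylcyclobutyl}methanone
Conditions: TBAF (2.2 equiv), AcOH (2.2 equiv), THF, 0 °C
Reagents that add atoms: none
Why: Fluoride-mediated desilylation of both aryl silyl ethers, buffered with acetic acid so that the phenoxides are protonated at once and the enolisable C1 is not disturbed.

Step 7
Reactants: 11 (2,4-dihydroxy-6-methoxyphenyl){(1R,2S,4R)-2-[(2E)-6-methylhepta-2,5-dien-2-yl]-4-phenylcyclobutyl}methanone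
Product: 12 isopanduratin A [(2,4-dihydroxy-6-methoxyphenyl)[(1R,2S,6R)-3-methyl-2-(3-methylbut-2-en-1-yl)-6-phenylcyclohex-3-en-1-yl]methanone]
Conditions: Sc(OTf)3 (20 mol %), 2,6-di-tert-butyl-4-methylpyridine (20 mol %), 4 Å MS, CH2Cl2, −20 °C → rt
Reagents that add atoms: none
Why: Sc(III) binds the o-hydroxyaryl ketone as a phenoxide/carbonyl chelate, the strained C1–C4 bond ionises to a chelated scandium enolate and an (E)-1,3-dialkyl-2-methylallyl cation held as a contact ion pair, and the enolate carbon recombines at the distal allyl terminus, a net [1,3]-shift. The closest known reaction type is the acid-promoted (zwitterionic) vinylcyclobutane–cyclohexene rearrangement of 2-alkenylcyclobutyl carbonyl compounds, the second stage of stepwise ionic Diels–Alder reactions, together with the Lewis-acid opening of donor–acceptor cyclobutanes. The six-membered ring closes by 6-endo-trig C-alkylation of the exocyclic enolate on the allyl cation, so that all three allyl carbons end in the ring. C6 is not touched and keeps its configuration; C2 is controlled by the E geometry of the allyl terminus (prenyl CH2 outside) and by a boat-like collapse with phenyl pseudo-equatorial and the chelated enolate oxygens held over the cation by Coulomb attraction (endo), which should put prenyl anti to phenyl and syn to the aroyl group; C1 is formed trans to phenyl, which is also its thermodynamic configuration. The step needs ionisation of the allylic C1–C4 bond rather than the benzylic C1–C6 bond and ring closure faster than fragmentation to chalcone and triene: the more stabilised trisubstituted allyl cation, the chelate and the low temperature should secure both, and the hindered pyridine keeps adventitious triflic acid away from the prenyl group.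

**Compound list**

1 | cardamonin, (E)-1-(2,4-dihydroxy-6-methoxyphenyl)-3-phenylprop-2-en-1-one | COc1cc(O)cc(O)c1C(=O)/C=C/c1ccccc1 | starting material
2 | (E)-1-[2,4-bis(tert-butyldimethylsilyloxy)-6-methoxyphenyl]-3-phenylprop-2-en-1-one | COc1cc(O[Si](C)(C)C(C)(C)C)cc(O[Si](C)(C)C(C)(C)C)c1C(=O)/C=C/c1ccccc1 | intermediate
3 | 5-bromo-2-methylpent-2-ene | CC(C)=CCCBr | starting material
4 | N-methoxy-N-methylprop-2-enamide | C=CC(=O)N(C)OC | starting material
5 | (4-methylpent-3-en-1-yl)magnesium bromide | CC(C)=CCC[Mg]Br | intermediate
6 | 7-methylocta-1,6-dien-3-one | C=CC(=O)CCC=C(C)C | intermediate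
7 | [2,4-bis(tert-butyldimethylsilyloxy)-6-methoxyphenyl][(1S,2S,4R)-2-(5-methylhex-4-enoyl)-4-phenylcyclobutyl]methanone | COc1cc(O[Si](C)(C)C(C)(C)C)cc(O[Si](C)(C)C(C)(C)C)c1C(=O)[C@H]1[C@H](c2ccccc2)C[C@@H]1C(=O)CCC=C(C)C | intermediate
8 | potassium (Z)-enolate of 7, enolised towards the chain CH2 | COc1cc(O[Si](C)(C)C(C)(C)C)cc(O[Si](C)(C)C(C)(C)C)c1C(=O)[C@H]1[C@H](c2ccccc2)C[C@@H]1/C([O-])=C/CC=C(C)C.[K+] | intermediate
9 | (1Z)-1-{(1S,2S,3R)-2-[2,4-bis(tert-butyldimethylsilyloxy)-6-methoxybenzoyl]-3-phenylcyclobutyl}-5-methylhexa-1,4-dien-1-yl trifluoromethanesulfonate | COc1cc(O[Si](C)(C)C(C)(C)C)cc(O[Si](C)(C)C(C)(C)C)c1C(=O)[C@H]1[C@H](c2ccccc2)C[C@@H]1/C(OS(=O)(=O)C(F)(F)F)=C/CC=C(C)C | intermediate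
10 | [2,4-bis(tert-butyldimethylsilyloxy)-6-methoxyphenyl]{(1R,2S,4R)-2-[(2E)-6-methylhepta-2,5-dien-2-yl]-4-phenylcyclobutyl}methanone | COc1cc(O[Si](C)(C)C(C)(C)C)cc(O[Si](C)(C)C(C)(C)C)c1C(=O)[C@H]1[C@H](c2ccccc2)C[C@@H]1/C(C)=C/CC=C(C)C | intermediate
11 | (2,4-dihydroxy-6-methoxyphenyl){(1R,2S,4R)-2-[(2E)-6-methylhepta-2,5-dien-2-yl]-4-phenylcyclobutyl}methanone | COc1cc(O)cc(O)c1C(=O)[C@H]1[C@H](c2ccccc2)C[C@@H]1/C(C)=C/CC=C(C)C | intermediate
12 | isopanduratin A, (2,4-dihydroxy-6-methoxyphenyl)[(1R,2S,6R)-3-methyl-2-(3-methylbut-2-en-1-yl)-6-phenylcyclohex-3-en-1-yl]methanone | COc1cc(O)cc(O)c1C(=O)[C@@H]1[C@H](CC=C(C)C)C(C)=CC[C@H]1c1ccccc1 | target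

**Step count.** Seven steps in total. The longest linear sequence is six steps (steps 1, 3, 4, 5, 6 and 7 from cardamonin); step 2 is a one-step side branch.

**Steps most likely to fail**

Step 7. The ion pair may collapse with poor endo/exo control at C2. It may also lose the C6 configuration, either by fragmenting to chalcone and triene before ring closure or by competing ionisation of the benzylic C1–C6 bond. The fallback replaces two-electron activation by single-electron activation and runs from 11 directly to 12. With La(OTf)3, Ru(bpy)3(PF6)2 and TMEDA in MeCN under visible light, the chelated aryl ketone should be reduced to its ketyl radical anion. β-Scission of the C1–C4 bond then gives a lanthanum enolate and an allyl radical, the radical closes on the enolate carbon at the distal terminus to the six-membered ring, and back electron transfer releases 12. The elementary steps are those of photoreductive ring-opening cycloadditions of aryl cyclopropyl ketones and of electron-transfer-initiated formal Diels–Alder reactions of 2'-hydroxychalcones. This fallback makes no new compound (F0).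

Step 3. The chalcone radical anion may dimerise reductively or add only sluggishly to the vinyl ketone, and the ortho,ortho'-disubstituted aryl ketone may bind the chiral Lewis acid poorly, which would lower the enantioselectivity. The fallback replaces asymmetric catalysis by resolution: 2 and 6 are combined under the achiral radical-anion conditions (Ru(bpy)3Cl2, LiBF4, i-Pr2NEt, MeCN, visible light), and the racemic all-trans cycloadduct is separated by preparative chiral SFC. Compound 7 is carried on into step 4, and its enantiomer, ent-7 F1, is set aside.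

Step 4. Deprotonation may occur in part at a cyclobutyl methine or give an E/Z enolate mixture that would end as the wrong alkene geometry, and the enolate may add to the neighbouring aryl ketone. The fallback builds the alkene by olefination instead of enolate triflation and cross-coupling. Chalcone 2 is combined with but-3-en-2-one under the conditions of step 3 to give the methyl ketone [2,4-bis(tert-butyldimethylsilyloxy)-6-methoxyphenyl][(1S,2S,4R)-2-acetyl-4-phenylcyclobutyl]methanone F2. Wittig olefination of F2 with the ylide from (4-methylpent-3-en-1-yl)triphenylphosphonium bromide and NaHMDS in THF should give 10 together with its (2Z)-isomer F3. The two are separated on silver nitrate-impregnated silica, and the route is rejoined at 10.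

**Further compounds**

F0 | step 7 | none | none
F1 | step 3 | ent-7, [2,4-bis(tert-butyldimethylsilyloxy)-6-methoxyphenyl][(1R,2R,4S)-2-(5-methylhex-4-enoyl)-4-phenylcyclobutyl]methanone | COc1cc(O[Si](C)(C)C(C)(C)C)cc(O[Si](C)(C)C(C)(C)C)c1C(=O)[C@@H]1[C@@H](c2ccccc2)C[C@H]1C(=O)CCC=C(C)C
F2 | step 4 | [2,4-bis(tert-butyldimethylsilyloxy)-6-methoxyphenyl][(1S,2S,4R)-2-acetyl-4-phenylcyclobutyl]methanone | COc1cc(O[Si](C)(C)C(C)(C)C)cc(O[Si](C)(C)C(C)(C)C)c1C(=O)[C@H]1[C@H](c2ccccc2)C[C@@H]1C(C)=O
F3 | step 4 | [2,4-bis(tert-butyldimethylsilyloxy)-6-methoxyphenyl]{(1R,2S,4R)-2-[(2Z)-6-methylhepta-2,5-dien-2-yl]-4-phenylcyclobutyl}methanone | COc1cc(O[Si](C)(C)C(C)(C)C)cc(O[Si](C)(C)C(C)(C)C)c1C(=O)[C@H]1[C@H](c2ccccc2)C[C@@H]1/C(C)=C\CC=C(C)C
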